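The numbers of this flask come from no measurement, and the outcome is calculated.

In a one-step world a living end Q keeps adding L to its chain, and no step ends that chain. This flask has 3 further steps, and the reckoning here follows what they do to a chain.

| flask | L | D | time |
|---|---|---|---|
| larch | 10 mM | 0.19 mM | 4.0 h |
| birch | 10 mM | 0.19 mM | 1.2 h |

    L + Q → E + Q, rate k1*[Q]*[L] (k1 = 1.89 /M/s)
    L + D → Q + E (k2 = 0.0169 /M/s)
    Q → J (k3 = 2.05 × 10⁻⁴ /s)
    Q + L → Q.L (k4 = 0.0342 /M/s)

- the average divides the monomer in chains by the number of chains begun, living and dead together
- run time (larch): 4.0 h

1. which of the two ends with the longer chains by the average number of monomer units in a chain (chains begun, living or dead) ("neither" if they lie within 10 %) (larch / birch / neither)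
2. average number of monomer units in a chain (chains begun, living or dead) at the end, larch
3. average number of monomer units in a chain (chains begun, living or dead) at the end, birch

The reckoning holds L at its charge, which makes growth pseudo-first-order, and takes chains as begun evenly in time. Both flasks share these charges.

1. At the start a living end adds L at 0.0189 /s.

2. The end stops growing in two ways: it falls to J at 2.05 × 10⁻⁴ /s, and it binds L into Q.L at 3.42 × 10⁻⁴ /s. Together these give a loss pace of 5.47 × 10⁻⁴ /s, and growth is far quicker than loss.

3. Integrating growth times survival over a chain's age gives a length of reach × (1 − exp(−loss pace × age)). The reach is growth pace over loss pace, the units one living end adds in its lifetime: 34.6.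

4. Younger chains fall short of the reach. With even beginnings, the mean shortfall is the fraction (1 − exp(−x))/x, where x counts the lifetimes the run lasts. Larch lasts 7.88 lifetimes and birch 2.36, so larch loses 12.7 % of the reach and birch 38.3 %.

5. The averages are therefore 30.2 for larch and 21.3 for birch, and the longer chains belong to larch.

The forecast, reckoned by hand in steps on the grounds that “no simple limit applies”, named larch, with 29.5 for larch and 22.5 for birch. It stands below this reckoning for larch and above it for birch.

The simulation gives larch as the longer, with 29.4 for larch and 22.5 for birch, so the forecast held.

The neighbouring flask is birch with L charged at 2.5 mM. Its loss pace is 2.91 × 10⁻⁴ /s, so the reach becomes 16.3. Its run lasts 1.25 lifetimes, which takes away 57.0 % of that reach and leaves an average of 7.01. The simulated average for this neighbouring flask is 7.92.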